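**Retrosynthetic overview**

1. Target 14 comes from hydrogenolysis of the penta-O-benzyl flavan 13; no stereocentre is touched.
2. Ring C (the pyran, the only ring that is built) is closed late: the keto-phenol 12 closes to a hemiketal and silane reduction of the cyclic oxocarbenium ion sets C2 cis to C4.
3. Key disconnection is C4–C(aryl, ring D). C4, the β-carbon of an enone and by nature an acceptor, is used as a donor (boron homoenolate 10) and joined to the iodine-bearing, electrophilic carbon of aryl iodide 5; this gives ketone 11 and sets C4.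
4. Boronate 10 comes from copper-catalysed asymmetric conjugate borylation of chalcone 9, itself from aldol condensation of 7 and 8.
5. Iodide 5 comes from phloroglucinol 1 and acid 2 by acylation, O-benzylation and iodination.

Assumption: 9-phenylnonanoic acid, 4-(benzyloxy)-2-hydroxybenzaldehyde and 1-[4-(benzyloxy)phenyl]ethan-1-one are taken as inexpensive catalogue chemicals.

The route is a paper design; no step has been run. The target has the 2,4-cis (2R,4R) configuration.

**Route**

Step 1
Reactants: 1 phloroglucinol (benzene-1,3,5-triol); 2 9-phenylnonanoic acid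
Product: 3 9-phenyl-1-(2,4,6-trihydroxyphenyl)nonan-1-one
Conditions: BF3·OEt2 (as medium), 90 °C, 3 h; then aq. NaOAc
Reagents that add atoms: none
Why: Friedel–Crafts acylation of the very electron-rich triol by the BF3-activated acid; the first acyl group deactivates the ring against a second.

Step 2
Reactants: 3 9-phenyl-1-(2,4,6-trihydroxyphenyl)nonan-1-one
Product: 4 9-phenyl-1-[2,4,6-tris(benzyloxy)phenyl]nonan-1-one
Conditions: BnBr (3.6 equiv), K2CO3 (5 equiv), DMF, 60 °C
Reagents that add atoms: benzyl bromide, BrCc1ccccc1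
Why: Williamson etherification of all three phenols; the polar aprotic solvent favours O- over C-alkylation and the heat drives the two chelated hydroxyls to completion.

Step 3
Reactants: 4 9-phenyl-1-[2,4,6-tris(benzyloxy)phenyl]nonan-1-one
Product: 5 1-[2,4,6-tris(benzyloxy)-3-iodophenyl]-9-phenylnonan-1-one
Conditions: NIS (1.05 equiv), TFA (0.3 equiv), MeCN, 0 °C → rt, dark
Reagents that add atoms: N-iodosuccinimide, O=C1CCC(=O)N1I
Why: Electrophilic aromatic iodination at one of the two equivalent free ring positions, each activated by two ortho and one para benzyloxy groups; one equivalent of reagent and the deactivating iodine stop it at mono-substitution.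

Step 4
Reactants: 6 4-(benzyloxy)-2-hydroxybenzaldehyde
Product: 7 4-(benzyloxy)-2-(methoxymethoxy)benzaldehyde
Conditions: MOMCl (1.5 equiv), K2CO3 (2 equiv), acetone, 50 °C
Reagents that add atoms: chloromethyl methyl ether, COCCl
Why: Williamson-type O-alkylation of the phenoxide; it marks the future ring oxygen O1 with the one group that can later be removed without touching benzyl ethers.

Step 5
Reactants: 7 4-(benzyloxy)-2-(methoxymethoxy)benzaldehyde; 8 1-[4-(benzyloxy)phenyl]ethan-1-one
Product: 9 (E)-3-[4-(benzyloxy)-2-(methoxymethoxy)phenyl]-1-[4-(benzyloxy)phenyl]prop-2-en-1-one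
Conditions: KOH (aq.), EtOH, rt, 16 h
Reagents that add atoms: none
Why: Claisen–Schmidt (crossed aldol) condensation of a non-enolisable aldehyde with the methyl ketone; E1cB dehydration gives the E-enone.

Step 6
Reactants: 9 (E)-3-[4-(benzyloxy)-2-(methoxymethoxy)phenyl]-1-[4-(benzyloxy)phenyl]prop-2-en-1-one
Product: 10 (3R)-3-[4-(benzyloxy)-2-(methoxymethoxy)phenyl]-1-[4-(benzyloxy)phenyl]-3-(4,4,5,5-tetramethyl-1,3,2-dioxaborolan-2-yl)propan-1-one
Conditions: B2pin2 (1.2 equiv), CuCl (5 mol%), NaOt-Bu (10 mol%), (S)-1-[(R)-2-(diphenylphosphino)ferrocenyl]ethyldicyclohexylphosphine (6 mol%), MeOH (2 equiv), THF, rt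
Reagents that add atoms: bis(pinacolato)diboron, CC1(C)OB(OC1(C)C)B1OC(C)(C)C(C)(C)O1
Why: Copper-catalysed asymmetric conjugate borylation, in which the chiral bisphosphine–copper boryl adds to one face of the enone β-carbon and methanol protonates the copper enolate, so the C–B stereocentre (future C4) is set as R; the ligand hand to use is whichever gives (R)-10 (the mirror-image ligand gives the antipode), confirmed by oxidation to the β-hydroxy ketone.

Step 7
Reactants: 10 (3R)-3-[4-(benzyloxy)-2-(methoxymethoxy)phenyl]-1-[4-(benzyloxy)phenyl]-3-(4,4,5,5-tetramethyl-1,3,2-dioxaborolan-2-yl)propan-1-one; 5 1-[2,4,6-tris(benzyloxy)-3-iodophenyl]-9-phenylnonan-1-one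
Product: 11 (3R)-3-[4-(benzyloxy)-2-(methoxymethoxy)phenyl]-1-[4-(benzyloxy)phenyl]-3-[2,4,6-tris(benzyloxy)-3-(9-phenylnonanoyl)phenyl]propan-1-one
Conditions: Pd2(dba)3 (5 mol%), PPh3 (80 mol%), Ag2O (1.5 equiv), DME, 85 °C, 24 h; 10 used at 1.5 equiv
Reagents that add atoms: none
Why: Proposed new method: the β-boryl ketone acts as a boron homoenolate, so C4 (normally the acceptor carbon of the enone) is the donor and the iodinated ring carbon the acceptor; Ag2O-assisted transmetalation of the secondary benzylic C–B bond to the arylpalladium iodide goes through a closed Pd–O–B transition state with retention, the large PPh3:Pd ratio and η3-benzyl stabilisation hold back β-hydride elimination to chalcone, and reductive elimination gives the C4–aryl bond as R; the closest known reaction type is the stereoretentive Suzuki–Miyaura coupling of enantioenriched secondary benzylic pinacol boronates (β-boryl carbonyl compounds included) with aryl iodides under Pd/PPh3/Ag2O, and what is new is the di-ortho-alkoxy aryl iodide together with the β-keto, ortho-alkoxy boronate.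

Step 8
Reactants: 11 (3R)-3-[4-(benzyloxy)-2-(methoxymethoxy)phenyl]-1-[4-(benzyloxy)phenyl]-3-[2,4,6-tris(benzyloxy)-3-(9-phenylnonanoyl)phenyl]propan-1-one
Product: 13 1-{2,4,6-tris(benzyloxy)-3-[(2R,4R)-7-(benzyloxy)-2-[4-(benzyloxy)phenyl]chroman-4-yl]phenyl}-9-phenylnonan-1-one, via keto-phenol 12 (not isolated)
Conditions: ZnBr2 (1 equiv), n-PrSH (2 equiv), CH2Cl2, 0 °C, 15 min; aqueous work-up, crude used directly; then Et3SiH (3 equiv), BF3·OEt2 (1.5 equiv), CH2Cl2, −78 → −30 °C
Reagents that add atoms: none
Why: Thiol-assisted Lewis-acid cleavage of the aryl MOM ether frees only the ring A phenol, which closes onto the ketone; BF3 then ionises the hemiketal to a 2-aryl oxocarbenium ion and Et3SiH delivers hydride axially to the face anti to the C4 aryl group (ionic hydrogenation, reductive etherification), so C2 becomes R and the two aryl groups end up cis, while the ring D oxygens stay benzylated and cannot compete for ring closure.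

Step 9
Reactants: 13 1-{2,4,6-tris(benzyloxy)-3-[(2R,4R)-7-(benzyloxy)-2-[4-(benzyloxy)phenyl]chroman-4-yl]phenyl}-9-phenylnonan-1-one
Product: 14 1-{2,4,6-trihydroxy-3-[(2R,4R)-7-hydroxy-2-(4-hydroxyphenyl)chroman-4-yl]phenyl}-9-phenylnonan-1-one (target, CNP0175574.1)
Conditions: H2 (1 atm), Pd/C (10 wt%), EtOAc–MeOH, rt
Reagents that add atoms: none
Why: Catalytic hydrogenolysis of the five benzyl ethers under neutral conditions; the hindered, hydrogen-bonded aryl ketone and the chroman C–O bond are left alone and neither stereocentre is involved, so no acid is present that could epimerise C2 or C4.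

**Compound list**

1 | phloroglucinol (benzene-1,3,5-triol) | Oc1cc(O)cc(O)c1 | starting material
2 | 9-phenylnonanoic acid | OC(=O)CCCCCCCCc1ccccc1 | starting material
3 | 9-phenyl-1-(2,4,6-trihydroxyphenyl)nonan-1-one | O=C(CCCCCCCCc1ccccc1)c1c(O)cc(O)cc1O | intermediate
4 | 9-phenyl-1-[2,4,6-tris(benzyloxy)phenyl]nonan-1-one | O=C(CCCCCCCCc1ccccc1)c1c(OCc2ccccc2)cc(OCc2ccccc2)cc1OCc1ccccc1 | intermediate
5 | 1-[2,4,6-tris(benzyloxy)-3-iodophenyl]-9-phenylnonan-1-one | O=C(CCCCCCCCc1ccccc1)c1c(OCc2ccccc2)cc(OCc2ccccc2)c(I)c1OCc1ccccc1 | intermediate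
6 | 4-(benzyloxy)-2-hydroxybenzaldehyde | O=Cc1ccc(OCc2ccccc2)cc1O | starting material
7 | 4-(benzyloxy)-2-(methoxymethoxy)benzaldehyde | O=Cc1ccc(OCc2ccccc2)cc1OCOC | intermediate
8 | 1-[4-(benzyloxy)phenyl]ethan-1-one | CC(=O)c1ccc(OCc2ccccc2)cc1 | starting material
9 | (E)-3-[4-(benzyloxy)-2-(methoxymethoxy)phenyl]-1-[4-(benzyloxy)phenyl]prop-2-en-1-one | O=C(/C=C/c1ccc(OCc2ccccc2)cc1OCOC)c1ccc(OCc2ccccc2)cc1 | intermediate
10 | (3R)-3-[4-(benzyloxy)-2-(methoxymethoxy)phenyl]-1-[4-(benzyloxy)phenyl]-3-(4,4,5,5-tetramethyl-1,3,2-dioxaborolan-2-yl)propan-1-one | O=C(C[C@@H](B1OC(C)(C)C(C)(C)O1)c1ccc(OCc2ccccc2)cc1OCOC)c1ccc(OCc2ccccc2)cc1 | intermediate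
11 | (3R)-3-[4-(benzyloxy)-2-(methoxymethoxy)phenyl]-1-[4-(benzyloxy)phenyl]-3-[2,4,6-tris(benzyloxy)-3-(9-phenylnonanoyl)phenyl]propan-1-one | O=C(C[C@H](c1ccc(OCc2ccccc2)cc1OCOC)c1c(OCc2ccccc2)cc(OCc2ccccc2)c(C(=O)CCCCCCCCc2ccccc2)c1OCc1ccccc1)c1ccc(OCc2ccccc2)cc1 | intermediate
12 | (3R)-3-[4-(benzyloxy)-2-hydroxyphenyl]-1-[4-(benzyloxy)phenyl]-3-[2,4,6-tris(benzyloxy)-3-(9-phenylnonanoyl)phenyl]propan-1-one (keto-phenol, in equilibrium with its cyclic hemiketal) | O=C(C[C@H](c1ccc(OCc2ccccc2)cc1O)c1c(OCc2ccccc2)cc(OCc2ccccc2)c(C(=O)CCCCCCCCc2ccccc2)c1OCc1ccccc1)c1ccc(OCc2ccccc2)cc1 | intermediate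
13 | 1-{2,4,6-tris(benzyloxy)-3-[(2R,4R)-7-(benzyloxy)-2-[4-(benzyloxy)phenyl]chroman-4-yl]phenyl}-9-phenylnonan-1-one | O=C(CCCCCCCCc1ccccc1)c1c(OCc2ccccc2)cc(OCc2ccccc2)c([C@@H]2C[C@H](c3ccc(OCc4ccccc4)cc3)Oc3cc(OCc4ccccc4)ccc32)c1OCc1ccccc1 | intermediate
14 | 1-{2,4,6-trihydroxy-3-[(2R,4R)-7-hydroxy-2-(4-hydroxyphenyl)chroman-4-yl]phenyl}-9-phenylnonan-1-one | O=C(CCCCCCCCc1ccccc1)c1c(O)cc(O)c([C@@H]2C[C@H](c3ccc(O)cc3)Oc3cc(O)ccc32)c1O | target

**Totals and risks**

Total step count: 9. Longest linear sequence: 6 (steps 4, 5, 6, 7, 8, 9; the other branch, steps 1, 2, 3, 7, 8, 9, is equally long).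

The three steps most likely to fail:

Step 7. The coupling has to bring a secondary benzylic boron carbon carrying an ortho-alkoxy aryl group onto an arylpalladium centre flanked by two benzyloxy groups. Slow transmetalation, β-hydride elimination back to chalcone 9, protodeboronation and loss of enantiopurity are all possible. Fallback: set out from chalcone 9 and iodide 5, bypass boronate 10, and join the same two carbons by an enantioselective reductive Heck reaction (Cacchi-type hydroarylation: Pd(OAc)2, (R)-BINAP, HCO2Na, DMF, 80 °C). Here the arylpalladium species from 5 adds across the enone with the aryl group going to the β-carbon, and formate-derived hydride releases the ketone. The route is rejoined at 11; this detour makes no new compound (F0). Its enantioselectivity is unproven and would need ligand screening.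

Step 8. The hydride may not discriminate the two faces of the oxocarbenium ion well enough, the silane may start to reduce an aryl ketone, or acid may cleave the C4–aryl bond. Fallback: set out from keto-phenol 12, purified after the first half of step 8, and fix C2 by catalyst control instead of substrate control. Noyori transfer hydrogenation (RuCl[(S,S)-TsDPEN](p-cymene), HCO2H/Et3N, rt) reduces only the unhindered aryl ketone and gives (1S,3R)-3-[4-(benzyloxy)-2-hydroxyphenyl]-1-[4-(benzyloxy)phenyl]-3-[2,4,6-tris(benzyloxy)-3-(9-phenylnonanoyl)phenyl]propan-1-ol F1. Mitsunobu etherification (PPh3, diisopropyl azodicarboxylate, THF, 0 °C) then closes ring C with inversion at the carbinol carbon and comes back to the route at 13.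

Step 2. The acylphloroglucinol anion is ambident, so C-benzylation and incomplete alkylation of the two chelated hydroxyls can cut the yield. Fallback: set out from acid 2 and reverse the order of events. Purchased 1,3,5-tris(benzyloxy)benzene F2 is acylated with the mixed anhydride formed in the flask from 2 and trifluoroacetic anhydride (CH2Cl2, 0 °C → rt). This Friedel–Crafts acylation of the pre-benzylated ring needs no phenoxide, bypasses 3 and comes back to the route at 4.

**Further compounds**

F0 | step 7 | none | none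
F1 | step 8 | (1S,3R)-3-[4-(benzyloxy)-2-hydroxyphenyl]-1-[4-(benzyloxy)phenyl]-3-[2,4,6-tris(benzyloxy)-3-(9-phenylnonanoyl)phenyl]propan-1-ol | O[C@@H](C[C@H](c1ccc(OCc2ccccc2)cc1O)c1c(OCc2ccccc2)cc(OCc2ccccc2)c(C(=O)CCCCCCCCc2ccccc2)c1OCc1ccccc1)c1ccc(OCc2ccccc2)cc1
F2 | step 2 | 1,3,5-tris(benzyloxy)benzene | c1ccccc1COc1cc(OCc2ccccc2)cc(OCc2ccccc2)c1
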